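**Retrosynthetic overview**

1. Caespitane 14 ⇐ triflate 13 ⇐ alcohols 12 and 11 ⇐ cyclohexenecarbaldehyde 10: the ring methyl is carried as CHO and the ring CH–CH2 unit as a C=C bond.
2. 10 ⇐ Diels–Alder union of the E‑bromodiene 8 with 2‑chloroacrolein 9, which forms the ring CH2–CH2 bond and the CHBr–C(Cl) bond and places Br and Cl trans.
3. Enabling feature: in the cyclohexane ring the oxane‑bearing C1 is para to C4(Cl)(CH3) and the C3–Br carbon is ortho to it, so with CH3 read as CHO and C1=C2 unsaturated the ring is an ortho/para [4+2] adduct. Bromochlorination of a cyclohexene opens diaxially and cannot give this trans‑diequatorial Br/Cl pair; an endo cycloaddition can.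
4. 8 ⇐ alkenyl triflate 5 ⇐ methyl ketone 3 ⇐ vinyl oxane 2 ⇐ (S)‑linalool 1 by bromoetherification.
5. Ring order: oxane first (step 1), cyclohexane second (step 6).

Key step: step 6

Assumption: (S)‑(+)‑linalool of high enantiomeric purity and 2‑chloroprop‑2‑enal (stabilised, distilled before use) are treated as purchasable starting materials.

**Route**

Step 1
Reactants: 1 (3S)‑3,7‑dimethylocta‑1,6‑dien‑3‑ol, (S)‑linalool
Product: 2 (2S,5R)‑5‑bromo‑2‑ethenyl‑2,6,6‑trimethyloxane
Conditions: TBCO (1.05 equiv), MeNO2, 0 °C to rt, dark; chromatographic separation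
Reagents that add atoms: 2,4,4,6‑tetrabromocyclohexa‑2,5‑dien‑1‑one (TBCO), O=C1C(Br)=CC(Br)(Br)C=C1Br
Why: Bromonium‑induced 6‑endo bromoetherification of the tertiary alcohol onto the more nucleophilic trisubstituted alkene (Markovnikov C–O bond formation, chair transition state with equatorial bromine) should give the oxane; C2 is carried over from (S)‑linalool, whereas C5 is expected to form together with its (2S,5S) epimer (vinyl and methyl compete for the equatorial site) and with oxolane regioisomers, from which 2 (Br trans to vinyl) is separated.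

Step 2
Reactants: 2 (2S,5R)‑5‑bromo‑2‑ethenyl‑2,6,6‑trimethyloxane
Product: 3 1‑[(2S,5R)‑5‑bromo‑2,6,6‑trimethyloxan‑2‑yl]ethan‑1‑one
Conditions: Pd(Quinox)Cl2 (5 mol %), AgSbF6 (12 mol %), tBuOOH (70% in water, 12 equiv), CH2Cl2, 0 °C to rt (Quinox = 2‑(4,5‑dihydro‑1,3‑oxazol‑2‑yl)quinoline)
Reagents that add atoms: tert‑butyl hydroperoxide, CC(C)(C)OO
Why: Tsuji–Wacker oxidation in its peroxide‑mediated, ligand‑controlled form should turn the terminal alkene next to the oxygen‑bearing carbon into the methyl ketone (Markovnikov oxidation) under neutral conditions that leave the secondary bromide and both stereocentres untouched.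

Step 3
Reactants: 3 1‑[(2S,5R)‑5‑bromo‑2,6,6‑trimethyloxan‑2‑yl]ethan‑1‑one
Product: 5 1‑[(2S,5R)‑5‑bromo‑2,6,6‑trimethyloxan‑2‑yl]ethenyl trifluoromethanesulfonate, via potassium enolate 4 (not isolated)
Conditions: KN(SiMe3)2, THF, −78 °C; then PhNTf2, −78 to 0 °C
Reagents that add atoms: N‑phenylbis(trifluoromethanesulfonimide) (PhNTf2), O=S(=O)(N(c1ccccc1)S(=O)(=O)C(F)(F)F)C(F)(F)F
Why: Kinetic enolisation of the only enolisable position (the methyl group) followed by O‑sulfonylation of the enolate (enol triflate formation) should give the 1,1‑disubstituted alkenyl triflate; at −78 °C the base should not eliminate the ring bromide and no stereocentre is involved.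

Step 4
Reactants: 5 1‑[(2S,5R)‑5‑bromo‑2,6,6‑trimethyloxan‑2‑yl]ethenyl trifluoromethanesulfonate; 6 (E)‑1,2‑bis(tributylstannyl)ethene
Product: 7 tributyl{(1E)‑3‑[(2S,5R)‑5‑bromo‑2,6,6‑trimethyloxan‑2‑yl]buta‑1,3‑dien‑1‑yl}stannane
Conditions: Pd(PPh3)4 (5 mol %), LiCl (3 equiv), 6 (2.5 equiv), THF, 65 °C
Reagents that add atoms: none
Why: Stille cross‑coupling of the alkenyl triflate (chloride‑assisted) with an excess of the E bis‑stannane should transfer a single stannylvinyl unit with retention of the E geometry, the hindered secondary alkyl bromide being inert toward zerovalent palladium under these conditions.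

Step 5
Reactants: 7 tributyl{(1E)‑3‑[(2S,5R)‑5‑bromo‑2,6,6‑trimethyloxan‑2‑yl]buta‑1,3‑dien‑1‑yl}stannane
Product: 8 (2S,5R)‑5‑bromo‑2‑[(3E)‑4‑bromobuta‑1,3‑dien‑2‑yl]‑2,6,6‑trimethyloxane
Conditions: NBS, MeCN, 0 °C, dark
Reagents that add atoms: N‑bromosuccinimide, O=C1CCC(=O)N1Br
Why: Electrophilic ipso‑substitution of the alkenyl–tin bond (bromodestannylation) proceeds with retention of configuration and much faster than attack on the diene, so the E‑1‑bromodiene should result.

Step 6
Reactants: 8 (2S,5R)‑5‑bromo‑2‑[(3E)‑4‑bromobuta‑1,3‑dien‑2‑yl]‑2,6,6‑trimethyloxane; 9 2‑chloroprop‑2‑enal (2‑chloroacrolein)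
Product: 10 (1R,2S)‑2‑bromo‑4‑[(2S,5R)‑5‑bromo‑2,6,6‑trimethyloxan‑2‑yl]‑1‑chlorocyclohex‑3‑ene‑1‑carbaldehyde
Conditions: (R)‑B‑(o‑tolyl)oxazaborolidine from (R)‑α,α‑diphenylprolinol (20 mol %), HNTf2 (18 mol %), 9 (3 equiv), CH2Cl2, −78 to −40 °C; Et3N quench
Reagents that add atoms: none
Why: Proposed new method: 2‑chloroacrolein bound through its carbonyl oxygen to the cationic boron centre (s‑trans enal, formyl C–H···O contact to the catalyst) should add to the s‑cis E‑bromodiene 8 in a concerted, asynchronous Diels–Alder reaction; the closest known reaction types are the oxazaborolidinium‑catalysed cycloadditions of 2‑halo‑ and 2‑methylacroleins with 2‑substituted butadienes and the thermal cycloadditions of 1‑bromo‑1,3‑dienes. The cyclohexene ring closes by an intermolecular suprafacial [4+2] mode in which the CH2 terminus of the diene joins the CH2 carbon of the enal and the CHBr terminus joins the chlorine‑bearing carbon. Regioselectivity is secured twice over, because the bromine at C1 and the oxanyl group at C3 of the diene both place the largest HOMO coefficient on the CH2 terminus, which pairs with the β‑carbon of the enal. The quaternary C1 (Cl, CHO) is set by the catalyst, whose aryl group shields one face of the bound enal, and C2 (Br) follows from the E geometry of the diene together with the endo position of the formyl group, so that Br is cis to CHO and trans to Cl. This trans Br/Cl pair, later diequatorial, is the arrangement that anti addition of BrCl to a 4‑substituted cyclohexene would deliver only in the series epimeric at the oxane‑bearing ring carbon. The step needs endo selectivity and catalyst control over the remote, enantiopure oxane; the bulky 3‑oxanyl group favours the s‑cis diene and sits far from both forming bonds, and the antipodal catalyst is equally accessible should the sense of induction, assigned here by analogy, prove opposite.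

Step 7
Reactants: 10 (1R,2S)‑2‑bromo‑4‑[(2S,5R)‑5‑bromo‑2,6,6‑trimethyloxan‑2‑yl]‑1‑chlorocyclohex‑3‑ene‑1‑carbaldehyde
Product: 11 [(1R,2S)‑2‑bromo‑4‑[(2S,5R)‑5‑bromo‑2,6,6‑trimethyloxan‑2‑yl]‑1‑chlorocyclohex‑3‑en‑1‑yl]methanol
Conditions: NaBH4, MeOH/THF, −40 to −20 °C; AcOH quench
Reagents that add atoms: none
Why: Borohydride reduction of the neopentyl‑type aldehyde (the usual handling of 2‑haloacrolein cycloadducts) at low temperature should leave the tertiary chloride and the allylic bromide intact and changes no stereocentre.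

Step 8
Reactants: 11 [(1R,2S)‑2‑bromo‑4‑[(2S,5R)‑5‑bromo‑2,6,6‑trimethyloxan‑2‑yl]‑1‑chlorocyclohex‑3‑en‑1‑yl]methanol
Product: 12 [(1R,2S,4S)‑2‑bromo‑4‑[(2S,5R)‑5‑bromo‑2,6,6‑trimethyloxan‑2‑yl]‑1‑chlorocyclohexyl]methanol
Conditions: 2‑nitrobenzenesulfonohydrazide (large excess, in portions), Et3N, CH2Cl2, rt
Reagents that add atoms: none
Why: Diimide reduction delivers two hydrogens in a concerted syn fashion without C–halogen cleavage, and attack on the cyclohexene face opposite the allylic C2 bromine and the cis CH2OH group (the chlorine face) should set C4 as S, that is, the oxane cis to bromine.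

Step 9
Reactants: 12 [(1R,2S,4S)‑2‑bromo‑4‑[(2S,5R)‑5‑bromo‑2,6,6‑trimethyloxan‑2‑yl]‑1‑chlorocyclohexyl]methanol
Product: 13 [(1R,2S,4S)‑2‑bromo‑4‑[(2S,5R)‑5‑bromo‑2,6,6‑trimethyloxan‑2‑yl]‑1‑chlorocyclohexyl]methyl trifluoromethanesulfonate
Conditions: Tf2O, pyridine, CH2Cl2, −78 to −30 °C; cold work‑up, used at once
Reagents that add atoms: trifluoromethanesulfonic anhydride, O=S(=O)(OS(=O)(=O)C(F)(F)F)C(F)(F)F
Why: O‑Sulfonylation (triflate formation) of the primary neopentyl alcohol at low temperature with a non‑nucleophilic base should proceed without touching any stereocentre.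

Step 10
Reactants: 13 [(1R,2S,4S)‑2‑bromo‑4‑[(2S,5R)‑5‑bromo‑2,6,6‑trimethyloxan‑2‑yl]‑1‑chlorocyclohexyl]methyl trifluoromethanesulfonate
Product: 14 caespitane, (2S,5R)‑5‑bromo‑2‑[(1S,3S,4S)‑3‑bromo‑4‑chloro‑4‑methylcyclohexyl]‑2,6,6‑trimethyloxane
Conditions: LiBHEt3, THF, −78 to 0 °C
Reagents that add atoms: none
Why: SN2 displacement of the primary triflate by the strongly nucleophilic hydride LiBHEt3 should convert CH2OTf into the methyl group on the chlorine‑bearing carbon, while the tertiary chloride and the two neopentyl‑type secondary bromides are much poorer electrophiles at this temperature, so all five stereocentres are retained.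

**Compound list**

1 | (3S)‑3,7‑dimethylocta‑1,6‑dien‑3‑ol, (S)‑linalool | O[C@](C)(C=C)CCC=C(C)C | starting material
2 | (2S,5R)‑5‑bromo‑2‑ethenyl‑2,6,6‑trimethyloxane | CC1(C)O[C@](C)(C=C)CC[C@H]1Br | intermediate
3 | 1‑[(2S,5R)‑5‑bromo‑2,6,6‑trimethyloxan‑2‑yl]ethan‑1‑one | CC1(C)O[C@](C)(C(C)=O)CC[C@H]1Br | intermediate
4 | potassium 1‑[(2S,5R)‑5‑bromo‑2,6,6‑trimethyloxan‑2‑yl]ethen‑1‑olate | CC1(C)O[C@](C)(C(=C)[O-])CC[C@H]1Br.[K+] | intermediate
5 | 1‑[(2S,5R)‑5‑bromo‑2,6,6‑trimethyloxan‑2‑yl]ethenyl trifluoromethanesulfonate | CC1(C)O[C@](C)(C(=C)OS(=O)(=O)C(F)(F)F)CC[C@H]1Br | intermediate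
6 | (E)‑1,2‑bis(tributylstannyl)ethene | CCCC[Sn](CCCC)(CCCC)/C=C/[Sn](CCCC)(CCCC)CCCC | starting material
7 | tributyl{(1E)‑3‑[(2S,5R)‑5‑bromo‑2,6,6‑trimethyloxan‑2‑yl]buta‑1,3‑dien‑1‑yl}stannane | CC1(C)O[C@](C)(C(=C)/C=C/[Sn](CCCC)(CCCC)CCCC)CC[C@H]1Br | intermediate
8 | (2S,5R)‑5‑bromo‑2‑[(3E)‑4‑bromobuta‑1,3‑dien‑2‑yl]‑2,6,6‑trimethyloxane | CC1(C)O[C@](C)(C(=C)/C=C/Br)CC[C@H]1Br | intermediate
9 | 2‑chloroprop‑2‑enal (2‑chloroacrolein) | C=C(Cl)C=O | starting material
10 | (1R,2S)‑2‑bromo‑4‑[(2S,5R)‑5‑bromo‑2,6,6‑trimethyloxan‑2‑yl]‑1‑chlorocyclohex‑3‑ene‑1‑carbaldehyde | CC1(C)O[C@](C)(C2CC[C@](C=O)(Cl)[C@@H](Br)C=2)CC[C@H]1Br | intermediate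
11 | [(1R,2S)‑2‑bromo‑4‑[(2S,5R)‑5‑bromo‑2,6,6‑trimethyloxan‑2‑yl]‑1‑chlorocyclohex‑3‑en‑1‑yl]methanol | CC1(C)O[C@](C)(C2CC[C@](CO)(Cl)[C@@H](Br)C=2)CC[C@H]1Br | intermediate
12 | [(1R,2S,4S)‑2‑bromo‑4‑[(2S,5R)‑5‑bromo‑2,6,6‑trimethyloxan‑2‑yl]‑1‑chlorocyclohexyl]methanol | CC1(C)O[C@](C)([C@H]2CC[C@](CO)(Cl)[C@@H](Br)C2)CC[C@H]1Br | intermediate
13 | [(1R,2S,4S)‑2‑bromo‑4‑[(2S,5R)‑5‑bromo‑2,6,6‑trimethyloxan‑2‑yl]‑1‑chlorocyclohexyl]methyl trifluoromethanesulfonate | CC1(C)O[C@](C)([C@H]2CC[C@](COS(=O)(=O)C(F)(F)F)(Cl)[C@@H](Br)C2)CC[C@H]1Br | intermediate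
14 | caespitane, (2S,5R)‑5‑bromo‑2‑[(1S,3S,4S)‑3‑bromo‑4‑chloro‑4‑methylcyclohexyl]‑2,6,6‑trimethyloxane | CC1(C)O[C@](C)([C@H]2CC[C@](C)(Cl)[C@@H](Br)C2)CC[C@H]1Br | target

**Step count and risks**

Total steps: 10. Longest linear sequence: 10 (from 1).

Steps most likely to fail:

Step 6 (Proposed new method). The electron‑poor bromodiene may react too slowly with the catalyst‑bound enal, endo or facial selectivity may erode, or the Lewis acid may ionise the allylic bromide of the adduct. The fallback gives up catalyst control and uses the mode in which 1‑bromodienes are known to react. It sets out from 8, which is heated with 9 without catalyst (toluene, hydroquinone, 60–80 °C in a sealed tube, or 10–12 kbar at room temperature). Because the oxane is enantiopure, the two endo ring antipodes are diastereomers: the cycloaddition should give 10 together with (1S,2R)‑2‑bromo‑4‑[(2S,5R)‑5‑bromo‑2,6,6‑trimethyloxan‑2‑yl]‑1‑chlorocyclohex‑3‑ene‑1‑carbaldehyde F1. The two are separated by chromatography and the route is rejoined at 10.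

Step 8. Diimide transfer to the hindered trisubstituted alkene may be too slow for useful conversion. The fallback moves the reduction to a metal catalyst on a substrate without a coordinating group. It sets out from 11, which is sulfonylated (Tf2O, pyridine, CH2Cl2, −78 °C) to [(1R,2S)‑2‑bromo‑4‑[(2S,5R)‑5‑bromo‑2,6,6‑trimethyloxan‑2‑yl]‑1‑chlorocyclohex‑3‑en‑1‑yl]methyl trifluoromethanesulfonate F2. This is hydrogenated with H2 (1–5 bar) and [Ir(cod)(PCy3)(py)][B(3,5‑(CF3)2C6H3)4] (2–5 mol %) in CH2Cl2 at 0 °C, where steric approach opposite the bromine and the CH2OTf group should again put hydrogen on the chlorine face. Short reaction times are needed to limit hydrogenolysis of the allylic bromide. The route is rejoined at 13.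

Step 10. Hydride displacement at the neopentyl carbon may be slow enough for ionisation with chlorine participation (1,2‑shift) or for reduction of a bromide to compete. The fallback replaces the polar displacement by a radical dehalogenation. It sets out from 12, which is converted by an Appel‑type iodination (I2, PPh3, imidazole, toluene, 60 °C) into (2S,5R)‑5‑bromo‑2‑[(1S,3S,4S)‑3‑bromo‑4‑chloro‑4‑(iodomethyl)cyclohexyl]‑2,6,6‑trimethyloxane F3. This is reduced with Bu3SnH (1.1 equiv) and Et3B/air in toluene at −78 °C, where the C–I bond is abstracted far faster than C–Br or C–Cl and the low temperature and high stannane concentration should outrun a 1,2‑chlorine shift of the primary radical. The route is rejoined at 14.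

**Further compounds**

F1 | step 6 | (1S,2R)‑2‑bromo‑4‑[(2S,5R)‑5‑bromo‑2,6,6‑trimethyloxan‑2‑yl]‑1‑chlorocyclohex‑3‑ene‑1‑carbaldehyde | CC1(C)O[C@](C)(C2CC[C@@](C=O)(Cl)[C@H](Br)C=2)CC[C@H]1Br
F2 | step 8 | [(1R,2S)‑2‑bromo‑4‑[(2S,5R)‑5‑bromo‑2,6,6‑trimethyloxan‑2‑yl]‑1‑chlorocyclohex‑3‑en‑1‑yl]methyl trifluoromethanesulfonate | CC1(C)O[C@](C)(C2CC[C@](COS(=O)(=O)C(F)(F)F)(Cl)[C@@H](Br)C=2)CC[C@H]1Br
F3 | step 10 | (2S,5R)‑5‑bromo‑2‑[(1S,3S,4S)‑3‑bromo‑4‑chloro‑4‑(iodomethyl)cyclohexyl]‑2,6,6‑trimethyloxane | CC1(C)O[C@](C)([C@H]2CC[C@](CI)(Cl)[C@@H](Br)C2)CC[C@H]1Br
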